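**Retrosynthetic overview**

1. The only ring is the 4-hydroxy-5,6-dihydro-2H-pyran-2-one (O1, C2–C6). It is closed in the last step by Dieckmann condensation (ring bond C3–C4) of the β-keto ester formed from the C1' acid (via its acyl Meldrum's acid) and methyl (R)-3-hydroxybutanoate, which supplies ring C6. The C8' carboxyl is unveiled from a CH2O–silyl group just before.
2. The strategy rests on the chain segment C3'H2–C4'H(CH3)–C5'H2–C6'H=C7'H (chain numbered from the ketone carbon C1'): a methyl-branched sp3 carbon one CH2 away from an sp2 carbon of the (E)-alkene. The C4'–CH3 and C5'–C6' bonds are both made in one flask from silylated pent-4-en-1-ol, Al(CH3)3 and an (E)-alkenyl iodide.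
3. The iodide (C6'–C8' with the (S)-2-methylbutyl branch) comes from (S)-1-bromo-2-methylbutane by malonate homologation and auxiliary-controlled hydroxymethylation, which sets C8'. The acyl carbon then becomes C7'=C6'–I by alkynylation and hydrozirconation–iodination.
4. Ring order: no ring exists until the final step, which closes the pyranone.

Key step: step 11

Assumption: the (−)-enantiomer of bis(1-neomenthylindenyl)zirconium dichloride is taken to give the (2R)-2-methylalkylalane from a 1-alkene; should alkene 18 respond in the opposite sense, the (+)-catalyst is used instead.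

**Route**

Step 1
Reactants: 1 (S)-1-bromo-2-methylbutane; 2 diethyl malonate
Product: 3 diethyl 2-[(2S)-2-methylbutyl]propanedioate
Conditions: NaOEt, NaI (cat.), EtOH, reflux; 2 in excess
Reagents that add atoms: none
Why: Malonic ester alkylation (SN2 of the malonate anion at the primary carbon of 1); the stereocentre is one carbon away from the reacting centre and is not touched.

Step 2
Reactants: 3 diethyl 2-[(2S)-2-methylbutyl]propanedioate
Product: 5 (4S)-4-methylhexanoic acid, via alkylmalonic acid 4 (not isolated)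
Conditions: KOH, EtOH/H2O, reflux; H2SO4 to pH 1; crude diacid neat, 170 °C
Reagents that add atoms: potassium hydroxide, [K+].[OH-]
Why: Saponification and thermal decarboxylation of the malonic acid (malonic ester synthesis) leave a CH2CO2H unit on the chain, with the remote stereocentre unaffected.

Step 3
Reactants: 5 (4S)-4-methylhexanoic acid; 6 (4S)-4-benzyl-1,3-oxazolidin-2-one
Product: 8 (4S)-4-benzyl-3-[(4S)-4-methylhexanoyl]-1,3-oxazolidin-2-one, via mixed pivalic anhydride 7 (not isolated)
Conditions: t-BuCOCl, Et3N, THF, −20 °C; then 6, LiCl, rt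
Reagents that add atoms: none
Why: N-acylation of the oxazolidinone by a mixed anhydride (LiCl/Et3N variant), which reacts at its less hindered carbonyl.

Step 4
Reactants: 8 (4S)-4-benzyl-3-[(4S)-4-methylhexanoyl]-1,3-oxazolidin-2-one
Product: 10 (4S)-4-benzyl-3-[(2R,4S)-2-(hydroxymethyl)-4-methylhexanoyl]-1,3-oxazolidin-2-one, via chlorotitanium enolate 9 (not isolated)
Conditions: TiCl4, i-Pr2NEt, CH2Cl2, 0 °C; then 1,3,5-trioxane, TiCl4, 0 °C
Reagents that add atoms: 1,3,5-trioxane, C1OCOCO1
Why: Evans titanium-enolate hydroxymethylation: the chelated (Z)-enolate 9 is attacked by the TiCl4-opened trioxane (an oxocarbenium ion) on the face away from the benzyl group of the auxiliary, which sets the new centre as 2R (the later C8').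

Step 5
Reactants: 10 (4S)-4-benzyl-3-[(2R,4S)-2-(hydroxymethyl)-4-methylhexanoyl]-1,3-oxazolidin-2-one
Product: 11 (4S)-4-benzyl-3-[(2R,4S)-2-({[tert-butyl(diphenyl)silyl]oxy}methyl)-4-methylhexanoyl]-1,3-oxazolidin-2-one
Conditions: TBDPSCl, imidazole, CH2Cl2, 0 °C to rt
Reagents that add atoms: tert-butyl(chloro)diphenylsilane, CC(C)(C)[Si](Cl)(c1ccccc1)c1ccccc1
Why: Imidazole-promoted silyl ether formation at the unhindered primary alcohol; the mild base should avoid retro-aldol loss of formaldehyde.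

Step 6
Reactants: 11 (4S)-4-benzyl-3-[(2R,4S)-2-({[tert-butyl(diphenyl)silyl]oxy}methyl)-4-methylhexanoyl]-1,3-oxazolidin-2-one
Product: 12 (2S,4S)-2-({[tert-butyl(diphenyl)silyl]oxy}methyl)-4-methylhexan-1-ol
Conditions: LiBH4, MeOH (1 equiv), THF, 0 °C
Reagents that add atoms: none
Why: Reductive cleavage of the N-acyl oxazolidinone by hydride attack at the exocyclic carbonyl gives the primary alcohol and returns the auxiliary; the bulky silyl ether is not expected to migrate between the two oxygens, so the centre is kept.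

Step 7
Reactants: 12 (2S,4S)-2-({[tert-butyl(diphenyl)silyl]oxy}methyl)-4-methylhexan-1-ol
Product: 13 (2R,4S)-2-({[tert-butyl(diphenyl)silyl]oxy}methyl)-4-methylhexanal
Conditions: Dess–Martin periodinane, NaHCO3, CH2Cl2, 0 °C to rt; used crude
Reagents that add atoms: none
Why: Dess–Martin oxidation under buffered, non-basic conditions should give the α-branched aldehyde without epimerisation.

Step 8
Reactants: 13 (2R,4S)-2-({[tert-butyl(diphenyl)silyl]oxy}methyl)-4-methylhexanal
Product: 14 tert-butyl{[(2S,4S)-2-ethynyl-4-methylhexyl]oxy}diphenylsilane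
Conditions: dimethyl (1-diazo-2-oxopropyl)phosphonate, K2CO3, MeOH, 0 °C to rt
Reagents that add atoms: dimethyl (1-diazo-2-oxopropyl)phosphonate, COP(=O)(OC)C(=[N+]=[N-])C(C)=O
Why: Ohira–Bestmann variant of the Seyferth–Gilbert homologation (addition of the diazomethylphosphonate anion, loss of phosphate and N2, 1,2-hydrogen shift) gives the terminal alkyne, the weak base at low temperature limiting α-epimerisation.

Step 9
Reactants: 14 tert-butyl{[(2S,4S)-2-ethynyl-4-methylhexyl]oxy}diphenylsilane
Product: 16 tert-butyl({(2S,4S)-2-[(E)-2-iodoethenyl]-4-methylhexyl}oxy)diphenylsilane, via alkenylzirconocene chloride 15 (not isolated)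
Conditions: Cp2Zr(H)Cl, THF, rt, dark; then I2, 0 °C
Reagents that add atoms: iodine, II
Why: Hydrozirconation with the Schwartz reagent adds Zr–H syn with zirconium on the terminal carbon, and iodinolysis of the C–Zr bond with retention gives the (E)-iodoalkene.

Step 10
Reactants: 17 pent-4-en-1-ol
Product: 18 tert-butyldimethyl(pent-4-en-1-yloxy)silane
Conditions: TBSCl, imidazole, CH2Cl2, rt
Reagents that add atoms: tert-butyl(chloro)dimethylsilane, CC(C)(C)[Si](C)(C)Cl
Why: Standard imidazole-promoted silylation of a primary alcohol.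

Step 11
Reactants: 18 tert-butyldimethyl(pent-4-en-1-yloxy)silane; 19 trimethylaluminium; 16 tert-butyl({(2S,4S)-2-[(E)-2-iodoethenyl]-4-methylhexyl}oxy)diphenylsilane
Product: 22 tert-butyl{[(4R,6E,8S,10S)-8-({[tert-butyl(diphenyl)silyl]oxy}methyl)-4,10-dimethyldodec-6-en-1-yl]oxy}dimethylsilane (the O1-TBDPS O9-TBS bis-silyl ether of (2S,3E,6R)-6-methyl-2-[(2S)-2-methylbutyl]non-3-ene-1,9-diol), via dimethylalkylalane 20 (not isolated), via alkylzinc triflate 21 (not isolated)
Conditions: Al(CH3)3, (−)-bis(1-neomenthylindenyl)zirconium dichloride (5 mol%), methylaluminoxane [Al(CH3)O]n, CH2Cl2, 0 °C to rt; evaporate CH2Cl2 and excess Al(CH3)3; Zn(OTf)2, DMF, 70 °C; then 16 (limiting), PdCl2[(2-Ph2PC6H4)2O] (5 mol%), i-Bu2AlH (10 mol%), rt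
Reagents that add atoms: trimethylaluminium (compound 19), C[Al](C)C
Why: Al(CH3)3, methylaluminoxane and the chiral zirconium dichloride form a cationic methylzirconocene that inserts the terminal alkene of 18 with methyl delivered to the internal carbon (C4'–CH3 bond), and alkyl exchange from zirconium to aluminium releases alane 20 and restarts the cycle (zirconium-catalysed asymmetric carboalumination, the ZACA reaction). The C4' stereocentre is set under catalyst control: the neomenthylindenyl ligands select the alkene face, and the (−)-catalyst is the one expected to give the (2R)-alane. After excess Al(CH3)3 has been pumped off, Zn(OTf)2 in DMF moves the 2-methylalkyl group to zinc (21), and zerovalent palladium made from PdCl2[(2-Ph2PC6H4)2O] and i-Bu2AlH adds oxidatively to the C–I bond of 16 with retention, accepts the alkyl group and forms C5'–C6' by reductive elimination (Negishi coupling; the closest known reaction is the one-pot carboalumination–alkenylation of 1-alkenes). No ring is closed in this step. The step needs enantioface selectivity, which only the catalyst supplies, so the minor C4' epimer would appear as a diastereomer of 22 to be removed by preparative chromatography; it needs retention of the (E) geometry, which the stereospecific oxidative addition and reductive elimination secure; and it needs coupling to outrun β-hydride elimination, which the wide-bite-angle diphosphine favours. Iodide 16 meets the aluminium reagent only after the excess Al(CH3)3 is gone, so its internal alkene and both silyl ethers should stay untouched.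

Step 12
Reactants: 22 tert-butyl{[(4R,6E,8S,10S)-8-({[tert-butyl(diphenyl)silyl]oxy}methyl)-4,10-dimethyldodec-6-en-1-yl]oxy}dimethylsilane
Product: 23 (4R,6E,8S,10S)-8-({[tert-butyl(diphenyl)silyl]oxy}methyl)-4,10-dimethyldodec-6-en-1-ol
Conditions: camphorsulfonic acid (cat.), MeOH/CH2Cl2, 0 °C
Reagents that add atoms: none
Why: Acid-catalysed methanolysis removes the primary tert-butyldimethylsilyl ether selectively, because the tert-butyldiphenylsilyl ether is far more stable to acid.

Step 13
Reactants: 23 (4R,6E,8S,10S)-8-({[tert-butyl(diphenyl)silyl]oxy}methyl)-4,10-dimethyldodec-6-en-1-ol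
Product: 24 (4R,6E,8S,10S)-8-({[tert-butyl(diphenyl)silyl]oxy}methyl)-4,10-dimethyldodec-6-enoic acid
Conditions: TEMPO (cat.), PhI(OAc)2, MeCN/H2O, rt
Reagents that add atoms: water, O
Why: Nitroxyl-catalysed (oxoammonium) oxidation of the primary alcohol through the aldehyde hydrate to the acid; the alkene and the silyl ether are inert.

Step 14
Reactants: 24 (4R,6E,8S,10S)-8-({[tert-butyl(diphenyl)silyl]oxy}methyl)-4,10-dimethyldodec-6-enoic acid; 25 2,2-dimethyl-1,3-dioxane-4,6-dione (Meldrum's acid)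
Product: 26 5-[(4R,6E,8S,10S)-8-({[tert-butyl(diphenyl)silyl]oxy}methyl)-1-hydroxy-4,10-dimethyldodec-6-en-1-ylidene]-2,2-dimethyl-1,3-dioxane-4,6-dione
Conditions: DCC, DMAP, CH2Cl2, 0 °C to rt; filter, wash with aq. KHSO4; used crude
Reagents that add atoms: none
Why: Carbodiimide/DMAP C-acylation of the acidic methylene of Meldrum's acid gives the enolised acyl Meldrum's acid, a masked acylketene.

Step 15
Reactants: 26 the acyl Meldrum's acid from step 14; 27 methyl (R)-3-hydroxybutanoate
Product: 29 methyl (3R)-3-{[(6R,8E,10S,12S)-10-({[tert-butyl(diphenyl)silyl]oxy}methyl)-6,12-dimethyl-3-oxotetradec-8-enoyl]oxy}butanoate, via acylketene 28 (not isolated)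
Conditions: 27 (1.5 equiv), toluene, 100 °C
Reagents that add atoms: none
Why: Thermal cycloreversion of the acyl Meldrum's acid loses acetone and CO2 to give acylketene 28, which the secondary alcohol of 27 traps as the β-keto ester; the carbinol C–O bond is not broken, so its R configuration is kept.

Step 16
Reactants: 29 the silylated β-keto ester from step 15
Product: 30 methyl (3R)-3-{[(6R,8E,10S,12S)-10-(hydroxymethyl)-6,12-dimethyl-3-oxotetradec-8-enoyl]oxy}butanoate
Conditions: HF·pyridine, pyridine, THF, 0 °C to rt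
Reagents that add atoms: none
Why: Fluoride cleavage of the Si–O bond under buffered, non-basic conditions should leave the β-keto ester and the β-acyloxy ester intact.

Step 17
Reactants: 30 the hydroxymethyl β-keto ester from step 16
Product: 31 methyl (3R)-3-{[(6R,8E,10S,12S)-10-formyl-6,12-dimethyl-3-oxotetradec-8-enoyl]oxy}butanoate
Conditions: Dess–Martin periodinane (1.2 equiv), NaHCO3, CH2Cl2, 0 °C, short time; used at once
Reagents that add atoms: none
Why: Dess–Martin oxidation of the primary alcohol is much faster than attack on the β-keto ester methylene, and the absence of amine base should keep the α-vinyl aldehyde from epimerising or moving its double bond into conjugation.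

Step 18
Reactants: 31 the aldehyde from step 17
Product: 32 (2S,3E,6R)-11-{[(2R)-4-methoxy-4-oxobutan-2-yl]oxy}-6-methyl-2-[(2S)-2-methylbutyl]-9,11-dioxoundec-3-enoic acid
Conditions: NaClO2, NaH2PO4, 2-methylbut-2-ene, t-BuOH/H2O, 0 °C to rt
Reagents that add atoms: sodium chlorite, [Na+].[O-]Cl=O
Why: Pinnick oxidation at mildly acidic pH, with 2-methylbut-2-ene scavenging hypochlorous acid, converts the aldehyde to the acid without disturbing the C2 stereocentre, the β,γ-alkene or the β-keto ester.

Step 19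
Reactants: 32 the keto ester acid from step 18
Product: 33 (2S,3E,6R)-9-[(6R)-4-hydroxy-6-methyl-2-oxo-5,6-dihydro-2H-pyran-3-yl]-6-methyl-2-[(2S)-2-methylbutyl]-9-oxonon-3-enoic acid (target)
Conditions: KOtBu (2.2 equiv), t-BuOH/THF, 0 °C to rt; aq. HCl to pH 2
Reagents that add atoms: none
Why: Dieckmann condensation: after the carboxylate has formed, the β-keto ester enolate carbon attacks the methyl ester carbonyl in a 6-exo-trig closure (ring bond C3–C4) and expels methoxide, the acidic tricarbonyl product being the thermodynamic sink, while ring C6 comes unchanged from 27 and C8' is shielded from deprotonation as its carboxylate.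

**Compound list**

1 | (S)-1-bromo-2-methylbutane | CC[C@H](C)CBr | starting material
2 | diethyl malonate | CCOC(=O)CC(=O)OCC | starting material
3 | diethyl 2-[(2S)-2-methylbutyl]propanedioate | CC[C@H](C)CC(C(=O)OCC)C(=O)OCC | intermediate
4 | 2-[(2S)-2-methylbutyl]propanedioic acid (not isolated) | CC[C@H](C)CC(C(=O)O)C(=O)O | intermediate
5 | (4S)-4-methylhexanoic acid | CC[C@H](C)CCC(=O)O | intermediate
6 | (4S)-4-benzyl-1,3-oxazolidin-2-one | O=C1N[C@@H](Cc2ccccc2)CO1 | starting material
7 | (4S)-4-methylhexanoic 2,2-dimethylpropanoic anhydride (not isolated) | CC[C@H](C)CCC(=O)OC(=O)C(C)(C)C | intermediate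
8 | (4S)-4-benzyl-3-[(4S)-4-methylhexanoyl]-1,3-oxazolidin-2-one | CC[C@H](C)CCC(=O)N1C(=O)OC[C@@H]1Cc1ccccc1 | intermediate
9 | trichlorotitanium (Z)-enolate of 8 (not isolated) | CC[C@H](C)C/C=C(\O[Ti](Cl)(Cl)Cl)N1C(=O)OC[C@@H]1Cc1ccccc1 | intermediate
10 | (4S)-4-benzyl-3-[(2R,4S)-2-(hydroxymethyl)-4-methylhexanoyl]-1,3-oxazolidin-2-one | CC[C@H](C)C[C@@H](C(=O)N1C(=O)OC[C@@H]1Cc1ccccc1)CO | intermediate
11 | (4S)-4-benzyl-3-[(2R,4S)-2-({[tert-butyl(diphenyl)silyl]oxy}methyl)-4-methylhexanoyl]-1,3-oxazolidin-2-one | CC[C@H](C)C[C@@H](C(=O)N1C(=O)OC[C@@H]1Cc1ccccc1)CO[Si](c1ccccc1)(c1ccccc1)C(C)(C)C | intermediate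
12 | (2S,4S)-2-({[tert-butyl(diphenyl)silyl]oxy}methyl)-4-methylhexan-1-ol | CC[C@H](C)C[C@@H](CO)CO[Si](c1ccccc1)(c1ccccc1)C(C)(C)C | intermediate
13 | (2R,4S)-2-({[tert-butyl(diphenyl)silyl]oxy}methyl)-4-methylhexanal | CC[C@H](C)C[C@@H](C=O)CO[Si](c1ccccc1)(c1ccccc1)C(C)(C)C | intermediate
14 | tert-butyl{[(2S,4S)-2-ethynyl-4-methylhexyl]oxy}diphenylsilane | CC[C@H](C)C[C@@H](C#C)CO[Si](c1ccccc1)(c1ccccc1)C(C)(C)C | intermediate
15 | chloro{(E)-2-[(2S,4S)-1-{[tert-butyl(diphenyl)silyl]oxy}-4-methylhexan-2-yl]ethenyl}bis(cyclopentadienyl)zirconium (not isolated) | CC[C@H](C)C[C@@H](/C=C/[Zr](Cl)(C1C=CC=C1)C1C=CC=C1)CO[Si](c1ccccc1)(c1ccccc1)C(C)(C)C | intermediate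
16 | tert-butyl({(2S,4S)-2-[(E)-2-iodoethenyl]-4-methylhexyl}oxy)diphenylsilane | CC[C@H](C)C[C@@H](/C=C/I)CO[Si](c1ccccc1)(c1ccccc1)C(C)(C)C | intermediate
17 | pent-4-en-1-ol | C=CCCCO | starting material
18 | tert-butyldimethyl(pent-4-en-1-yloxy)silane | C=CCCCO[Si](C)(C)C(C)(C)C | intermediate
19 | trimethylaluminium | C[Al](C)C | starting material
20 | [(2R)-5-{[tert-butyl(dimethyl)silyl]oxy}-2-methylpentyl]dimethylalumane (not isolated) | C[Al](C)C[C@H](C)CCCO[Si](C)(C)C(C)(C)C | intermediate
21 | [(2R)-5-{[tert-butyl(dimethyl)silyl]oxy}-2-methylpentyl]zinc trifluoromethanesulfonate (not isolated) | FC(F)(F)S(=O)(=O)O[Zn]C[C@H](C)CCCO[Si](C)(C)C(C)(C)C | intermediate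
22 | tert-butyl{[(4R,6E,8S,10S)-8-({[tert-butyl(diphenyl)silyl]oxy}methyl)-4,10-dimethyldodec-6-en-1-yl]oxy}dimethylsilane | CC[C@H](C)C[C@@H](/C=C/C[C@H](C)CCCO[Si](C)(C)C(C)(C)C)CO[Si](c1ccccc1)(c1ccccc1)C(C)(C)C | intermediate
23 | (4R,6E,8S,10S)-8-({[tert-butyl(diphenyl)silyl]oxy}methyl)-4,10-dimethyldodec-6-en-1-ol | CC[C@H](C)C[C@@H](/C=C/C[C@H](C)CCCO)CO[Si](c1ccccc1)(c1ccccc1)C(C)(C)C | intermediate
24 | (4R,6E,8S,10S)-8-({[tert-butyl(diphenyl)silyl]oxy}methyl)-4,10-dimethyldodec-6-enoic acid | CC[C@H](C)C[C@@H](/C=C/C[C@H](C)CCC(=O)O)CO[Si](c1ccccc1)(c1ccccc1)C(C)(C)C | intermediate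
25 | 2,2-dimethyl-1,3-dioxane-4,6-dione (Meldrum's acid) | CC1(C)OC(=O)CC(=O)O1 | starting material
26 | 5-[(4R,6E,8S,10S)-8-({[tert-butyl(diphenyl)silyl]oxy}methyl)-1-hydroxy-4,10-dimethyldodec-6-en-1-ylidene]-2,2-dimethyl-1,3-dioxane-4,6-dione | CC[C@H](C)C[C@@H](/C=C/C[C@H](C)CCC(O)=C1C(=O)OC(C)(C)OC1=O)CO[Si](c1ccccc1)(c1ccccc1)C(C)(C)C | intermediate
27 | methyl (R)-3-hydroxybutanoate | C[C@@H](O)CC(=O)OC | starting material
28 | (6R,8E,10S,12S)-10-({[tert-butyl(diphenyl)silyl]oxy}methyl)-6,12-dimethyltetradeca-1,8-diene-1,3-dione (acylketene, not isolated) | CC[C@H](C)C[C@@H](/C=C/C[C@H](C)CCC(=O)C=C=O)CO[Si](c1ccccc1)(c1ccccc1)C(C)(C)C | intermediate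
29 | methyl (3R)-3-{[(6R,8E,10S,12S)-10-({[tert-butyl(diphenyl)silyl]oxy}methyl)-6,12-dimethyl-3-oxotetradec-8-enoyl]oxy}butanoate | CC[C@H](C)C[C@@H](/C=C/C[C@H](C)CCC(=O)CC(=O)O[C@H](C)CC(=O)OC)CO[Si](c1ccccc1)(c1ccccc1)C(C)(C)C | intermediate
30 | methyl (3R)-3-{[(6R,8E,10S,12S)-10-(hydroxymethyl)-6,12-dimethyl-3-oxotetradec-8-enoyl]oxy}butanoate | CC[C@H](C)C[C@@H](/C=C/C[C@H](C)CCC(=O)CC(=O)O[C@H](C)CC(=O)OC)CO | intermediate
31 | methyl (3R)-3-{[(6R,8E,10S,12S)-10-formyl-6,12-dimethyl-3-oxotetradec-8-enoyl]oxy}butanoate | CC[C@H](C)C[C@@H](/C=C/C[C@H](C)CCC(=O)CC(=O)O[C@H](C)CC(=O)OC)C=O | intermediate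
32 | (2S,3E,6R)-11-{[(2R)-4-methoxy-4-oxobutan-2-yl]oxy}-6-methyl-2-[(2S)-2-methylbutyl]-9,11-dioxoundec-3-enoic acid | CC[C@H](C)C[C@@H](/C=C/C[C@H](C)CCC(=O)CC(=O)O[C@H](C)CC(=O)OC)C(=O)O | intermediate
33 | (2S,3E,6R)-9-[(6R)-4-hydroxy-6-methyl-2-oxo-5,6-dihydro-2H-pyran-3-yl]-6-methyl-2-[(2S)-2-methylbutyl]-9-oxonon-3-enoic acid | CC[C@H](C)C[C@@H](/C=C/C[C@H](C)CCC(=O)C1=C(O)C[C@@H](C)OC1=O)C(=O)O | target

**Step count**

Total: 19 steps. Longest linear sequence: 18 steps (steps 1–9 and 11–19, from (S)-1-bromo-2-methylbutane); step 10 is a one-step side branch.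

**Steps most likely to fail, with fallbacks**

Step 11. The carboalumination may discriminate the alkene faces incompletely, leaving the C4' epimer as a diastereomer that is hard to separate. A methyl group rather than the 2-methylalkyl group may also pass from the mixed alkylmetal to palladium and use up iodide 16. The fallback sets out from 18 (with 16 as partner) and comes back at 22. Alkene 18 is carboaluminated as in step 11 to alane 20, which is oxidised with O2 to (2R)-5-{[tert-butyl(dimethyl)silyl]oxy}-2-methylpentan-1-ol F1. Lipase-catalysed acetylation (lipase from Burkholderia cepacia, vinyl acetate) is expected to convert the minor (2S)-alcohol faster, into (2S)-5-{[tert-butyl(dimethyl)silyl]oxy}-2-methylpentyl acetate F2, which is removed by chromatography. The purified F1 is converted (I2, PPh3, imidazole) into tert-butyl{[(4R)-5-iodo-4-methylpentyl]oxy}dimethylsilane F3. Zinc insertion (Zn dust, LiCl, THF) gives [(2R)-5-{[tert-butyl(dimethyl)silyl]oxy}-2-methylpentyl]zinc iodide F4, which carries no methyl group, and its coupling with 16 under Pd(PPh3)4 catalysis gives 22.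

Step 17. The new aldehyde may epimerise at its α-carbon or pull the neighbouring double bond into conjugation, and the periodinane may attack the β-keto ester methylene. The fallback sets out from 29 and comes back at 33; it closes the ring before the oxidation. Dieckmann closure of 29 (KOtBu, 1.1 equiv, t-BuOH/THF) gives (6R)-3-[(4R,6E,8S,10S)-8-({[tert-butyl(diphenyl)silyl]oxy}methyl)-4,10-dimethyldodec-6-enoyl]-4-hydroxy-6-methyl-5,6-dihydro-2H-pyran-2-one F5. HF·pyridine gives (6R)-4-hydroxy-3-[(4R,6E,8S,10S)-8-(hydroxymethyl)-4,10-dimethyldodec-6-enoyl]-6-methyl-5,6-dihydro-2H-pyran-2-one F6. A single-operation oxidation (TEMPO cat., PhI(OAc)2, MeCN/H2O), in which the aldehyde is consumed as its hydrate as it forms, then gives 33.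

Step 19. Base-induced elimination of the β-acyloxy group of the hydroxybutanoate unit, or ester exchange, may outrun the ring closure. The fallback sets out from 27 and 24 and comes back at 33; it attaches the side chain to a preformed ring. Claisen condensation of 27 with the lithium enolate of tert-butyl acetate (excess, THF, −78 °C) gives tert-butyl (5R)-5-hydroxy-3-oxohexanoate F7, and trifluoroacetic acid closes it to (6R)-6-methyloxane-2,4-dione F8. Coupling of F8 with acid 24 (DCC, DMAP, CH2Cl2) should give the enol ester (2R)-2-methyl-6-oxo-3,6-dihydro-2H-pyran-4-yl (4R,6E,8S,10S)-8-({[tert-butyl(diphenyl)silyl]oxy}methyl)-4,10-dimethyldodec-6-enoate F9. DMAP is expected to convert F9 by O-to-C acyl shift into the silylated acylpyranone F5. Desilylation to the hydroxymethyl acylpyranone F6 and its oxidation, as in the fallback to step 17, lead to 33.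

**Further compounds**

F1 | step 11 | (2R)-5-{[tert-butyl(dimethyl)silyl]oxy}-2-methylpentan-1-ol | OC[C@H](C)CCCO[Si](C)(C)C(C)(C)C
F2 | step 11 | (2S)-5-{[tert-butyl(dimethyl)silyl]oxy}-2-methylpentyl acetate | CC(=O)OC[C@@H](C)CCCO[Si](C)(C)C(C)(C)C
F3 | step 11 | tert-butyl{[(4R)-5-iodo-4-methylpentyl]oxy}dimethylsilane | IC[C@H](C)CCCO[Si](C)(C)C(C)(C)C
F4 | step 11 | [(2R)-5-{[tert-butyl(dimethyl)silyl]oxy}-2-methylpentyl]zinc iodide | I[Zn]C[C@H](C)CCCO[Si](C)(C)C(C)(C)C
F5 | step 17 | (6R)-3-[(4R,6E,8S,10S)-8-({[tert-butyl(diphenyl)silyl]oxy}methyl)-4,10-dimethyldodec-6-enoyl]-4-hydroxy-6-methyl-5,6-dihydro-2H-pyran-2-one | CC[C@H](C)C[C@@H](/C=C/C[C@H](C)CCC(=O)C1=C(O)C[C@@H](C)OC1=O)CO[Si](c1ccccc1)(c1ccccc1)C(C)(C)C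
F6 | step 17 | (6R)-4-hydroxy-3-[(4R,6E,8S,10S)-8-(hydroxymethyl)-4,10-dimethyldodec-6-enoyl]-6-methyl-5,6-dihydro-2H-pyran-2-one | CC[C@H](C)C[C@@H](/C=C/C[C@H](C)CCC(=O)C1=C(O)C[C@@H](C)OC1=O)CO
F7 | step 19 | tert-butyl (5R)-5-hydroxy-3-oxohexanoate | C[C@@H](O)CC(=O)CC(=O)OC(C)(C)C
F8 | step 19 | (6R)-6-methyloxane-2,4-dione | C[C@@H]1CC(=O)CC(=O)O1
F9 | step 19 | (2R)-2-methyl-6-oxo-3,6-dihydro-2H-pyran-4-yl (4R,6E,8S,10S)-8-({[tert-butyl(diphenyl)silyl]oxy}methyl)-4,10-dimethyldodec-6-enoate | CC[C@H](C)C[C@@H](/C=C/C[C@H](C)CCC(=O)OC1=CC(=O)O[C@H](C)C1)CO[Si](c1ccccc1)(c1ccccc1)C(C)(C)C
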